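**Plan**

1. Numbering (eudesmane): ring B = C5–C10 (C7 carries isopropyl, C6 carries O, C10 carries methyl), ring A = C1–C5/C10 (C1 = CHOH, C4 = C(O)(C15H2O)); the orthoester carbon joins O4, O6 and O15.
2. Cuts: (a) the three orthoester C–O bonds, giving tetraol 21 and trimethyl orthocinnamate; (b) ring A at C1–C2 and C3–C4, giving aldehyde ester 14 and phenyl vinyl sulfone as the C2–C3 unit; (c) C5–C4 and C10–C1, giving piperitone, a vinyl nucleophile and ethyl glyoxylate.
3. Forward: ring B is taken from (−)-menthone; a benzylidene 1,3-dioxane across O4/O6 serves as a temporary ring; ring A is closed in one operation by a Michael–aldol annulation; the sulfone and the acetal are then removed and the orthoester cage is closed last.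
4. Enabling feature: C4 is α to the C15 ester and carries O4, so inside the O4/O6 dioxane it is the only enolisable carbon, while C1 is a non-enolisable aldehyde on quaternary C10; both sit equatorial and 1,4 to each other across the C5–C10 bond of ring B, so a two-carbon acceptor/donor can bridge them.
5. Stereochemistry: C7 from menthone; C10 and C5 from the tandem cuprate addition/aldol (axial attack cis to isopropyl, then anti to vinyl); C6 from chelate-controlled reduction; C4 from equatorial attack on the dioxane enolate and C1 from the reversible sulfone aldol (both in the key step); the orthoester carbon from the cage.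

Key step: step 6

Remark: (S)-piperitone and trimethyl orthocinnamate are treated as not reliably purchasable and are made in steps 1 and 10; the carbinol centre at C4 created in step 2 becomes trigonal in step 6, so either C4 epimer ends in the same product.

Step 1
Reactants: 1 (−)-menthone
Product: 4 (S)-(+)-piperitone, via lithium enolate 2 (not isolated), via alpha-sulfilimino ketone 3 (not isolated)
Conditions: LiN(iPr)2, THF, −78 °C; then N-tert-butylbenzenesulfinimidoyl chloride, −78 °C
Reagents that add atoms: none
Why: Mukaiyama dehydrogenation: kinetic deprotonation on the CH2 side, sulfur attack and syn-elimination of the sulfenamide through the methyl-bearing β-CH should give the conjugated enone, while the isopropyl-bearing centre (later C7) on the other side of the carbonyl is not deprotonated at −78 °C.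

Step 2
Reactants: 4 (S)-(+)-piperitone; 5 vinylmagnesium bromide; 6 ethyl glyoxylate
Product: 8 ethyl (2R)-2-[(1S,2R,5S)-2-ethenyl-2-methyl-6-oxo-5-(propan-2-yl)cyclohexyl]-2-hydroxyacetate, via bromomagnesium enolate 7 (not isolated)
Conditions: CuBr·SMe2 (20 mol %), THF, −40 °C; then 6 (freshly cracked, toluene), −78 °C; sat. aq NH4Cl, −78 °C
Reagents that add atoms: vinylmagnesium bromide C=C[Mg]Br; ethyl glyoxylate CCOC(=O)C=O
Why: Copper-catalysed conjugate addition with aldol trapping of the regio-defined enolate: vinyl should enter axially on the half-chair with pseudo-equatorial isopropyl and hence cis to isopropyl (sets C10), glyoxylate should add at C5 anti to the axial vinyl (sets C5), and the closed Zimmerman–Traxler transition state of the (E)-enolate should favour the anti carbinol at C4.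

Step 3
Reactants: 8 ethyl (2R)-2-[(1S,2R,5S)-2-ethenyl-2-methyl-6-oxo-5-(propan-2-yl)cyclohexyl]-2-hydroxyacetate
Product: 10 ethyl (2R)-2-[(1R,2R,5S,6R)-2-ethenyl-6-hydroxy-2-methyl-5-(propan-2-yl)cyclohexyl]-2-hydroxyacetate, via diethylboron chelate 9 (not isolated)
Conditions: Et2BOMe, THF/MeOH (4:1), −78 °C; NaBH4, −78 → −40 °C; AcOH, then MeOH co-evaporation
Reagents that add atoms: none
Why: Narasaka–Prasad reduction: the boron chelate of the anti aldol is a half-chair with C15 and C10 equatorial, and external hydride should add axially to C6 from the face away from the axial isopropyl, giving the 1,3-syn diol with O6 trans to the C5 side chain and cis to isopropyl (sets C6) and removing the epimerisable ketone next to C7; the α-hydroxy ester is not reduced at this temperature.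

Step 4
Reactants: 10 ethyl (2R)-2-[(1R,2R,5S,6R)-2-ethenyl-6-hydroxy-2-methyl-5-(propan-2-yl)cyclohexyl]-2-hydroxyacetate; 11 benzaldehyde dimethyl acetal
Product: 12 O4/O6-benzylidene acetal of 10
Conditions: PPTS (cat.), CH2Cl2, rt
Reagents that add atoms: benzaldehyde dimethyl acetal COC(OC)c1ccccc1
Why: Thermodynamic transacetalisation should close the all-equatorial 2-phenyl-1,3-dioxane trans-fused to ring B (phenyl equatorial), which masks both hydroxyls, locks ring B with isopropyl and methyl axial and leaves C4–H as the only acidic CH; the mild acid and prompt use limit lactonisation of O6 onto the ester.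

Step 5
Reactants: 12 O4/O6-benzylidene acetal of 10
Product: 14 C10-formyl benzylidene acetal ester, via ozonide 13 (not isolated)
Conditions: O3, CH2Cl2, −78 °C, stopped at first excess; then PPh3, −78 °C → rt
Reagents that add atoms: ozone [O-][O+]=O
Why: Ozonolysis of the only alkene with reductive work-up should give the non-enolisable neopentyl aldehyde (C1), the acetal C–H reacting with ozone far more slowly than the vinyl group at −78 °C.

Step 6
Reactants: 14 C10-formyl benzylidene acetal ester; 15 phenyl vinyl sulfone
Product: 18 ring A hydroxy sulfone, via lithium ester enolate 16 (not isolated), via lithiated Michael adduct 17 (not isolated)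
Conditions: lithium 2,2,6,6-tetramethylpiperidide (1.05 equiv), THF, −78 °C; then 15, −78 → 0 °C; sat. aq NH4Cl
Reagents that add atoms: phenyl vinyl sulfone C=CS(=O)(=O)c1ccccc1
Why: The amide removes the C4–H (α to the C15 ester and to O4) to give the exocyclic enolate 16, which adds to the vinyl sulfone (C3–C4 bond), and the α-sulfonyl carbanion 17 then adds to the C1 aldehyde (C1–C2 bond) to give the lithium alkoxide of 18. The closest known reaction type is a Michael-initiated ring closure, that is, enolate conjugate addition to a vinyl sulfone followed by Julia-type addition of the sulfonyl carbanion to an aldehyde, used here as a formal [4+2] annulation. Ring A closes by 6-exo-trig attack of the carbanion on the aldehyde carbonyl through a chair in which the C4–C3 and C10–C1 bonds are equatorial on the dioxane and on ring B, so the decalin is trans-fused by construction. C4 is controlled by the chair dioxane trans-fused to ring B: the acceptor should approach the enolate on the face of H5 (equatorial attack), the other face being screened by C6 and the syn-axial hydrogens, which places C3 equatorial and the ester (C15) axial. C1 is controlled by the reversibility of the sulfonyl-carbanion addition on warming to 0 °C, which should settle the alkoxide equatorial and trans to the equatorial sulfone with lithium bridging; the sulfone-bearing C2 is a temporary centre removed in step 7. The step needs deprotonation at C4 without attack on the aldehyde (secured by the hindered hydride-free amide, the quaternary C10 and the acetal that leaves C4–H as the only acidic CH) and ring closure faster than vinyl sulfone oligomerisation (secured by the aldehyde held 1,4 to C4 across C5–C10).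

Step 7
Reactants: 18 ring A hydroxy sulfone
Product: 19 ethyl 4,6-O-benzylidene-1-hydroxy ester (C2 = CH2)
Conditions: Na(Hg) (6%), Na2HPO4, MeOH/THF, −20 °C
Reagents that add atoms: none
Why: Reductive desulfonylation: electron transfer cleaves the C2–S bond and the resulting carbanion is protonated by methanol faster than it can expel the free β-hydroxyl, so C2 becomes CH2 with the C1 carbinol kept, the phosphate buffer suppressing retro-aldol opening.

Step 8
Reactants: 19 ethyl 4,6-O-benzylidene-1-hydroxy ester (C2 = CH2)
Product: 20 4,6-O-benzylidene-1,15-diol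
Conditions: LiAlH4, THF, 0 °C
Reagents that add atoms: none
Why: Hydride reduction of the axial ester to the primary alcohol C15–OH; the benzylidene acetal is inert and the C1 alkoxide only consumes hydride.

Step 9
Reactants: 20 4,6-O-benzylidene-1,15-diol
Product: 21 (1S,4S,5R,6R,7S,10S)-eudesmane-1,4,6,15-tetraol
Conditions: H2 (1 atm), Pd(OH)2/C, MeOH/EtOAc, rt
Reagents that add atoms: none
Why: Hydrogenolysis of the benzylic C–O bonds of the benzylidene acetal should free O4 and O6 with no change at any stereocentre.

Step 10
Reactants: 22 (E)-β-bromostyrene; 23 tetramethyl orthocarbonate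
Product: 25 trimethyl orthocinnamate, via styrylmagnesium bromide 24 (not isolated)
Conditions: Mg, THF, rt; then 23, reflux
Reagents that add atoms: (E)-β-bromostyrene Br/C=C/c1ccccc1; tetramethyl orthocarbonate COC(OC)(OC)OC
Why: Tschitschibabin orthoester synthesis: the alkenyl Grignard reagent, formed with retention of the (E) geometry, displaces one methoxide of the orthocarbonate.

Step 11
Reactants: 21 (1S,4S,5R,6R,7S,10S)-eudesmane-1,4,6,15-tetraol; 25 trimethyl orthocinnamate
Product: 26 CNP0190302.1
Conditions: CSA (5 mol %), CH2Cl2, 4 Å MS, rt; then Et3N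
Reagents that add atoms: trimethyl orthocinnamate COC(OC)(OC)/C=C/c1ccccc1
Why: Acid-catalysed orthoester exchange under thermodynamic control: only the 4,6,15-triol array (equatorial O4 and O6 in peri relation plus the axial CH2O on C4) can close the 2,7,8-trioxabicyclo[3.2.1]octane cage, so the equatorial 1-OH should stay free and the configuration of the orthoester carbon is dictated by the cage.

**Compound list**

1 | (−)-menthone, (2S,5R)-5-methyl-2-(propan-2-yl)cyclohexan-1-one | CC(C)[C@@H]1CC[C@@H](C)CC1=O | starting material
2 | lithium enolate of 1 on the CH2 side | CC(C)[C@@H]1CC[C@@H](C)C=C1[O-].[Li+] | intermediate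
3 | 6-(N-tert-butyl-S-phenylsulfinimidoyl)menthone (new centres undefined) | CC(C)[C@@H]1CC[C@@H](C)C(S(=NC(C)(C)C)c2ccccc2)C1=O | intermediate
4 | (S)-(+)-piperitone, (6S)-3-methyl-6-(propan-2-yl)cyclohex-2-en-1-one | CC(C)[C@@H]1CCC(C)=CC1=O | intermediate
5 | vinylmagnesium bromide | C=C[Mg]Br | starting material
6 | ethyl glyoxylate | CCOC(=O)C=O | starting material
7 | bromomagnesium enolate (C5=C6–OMgBr) of the conjugate adduct, vinyl on C10 cis to the C7 isopropyl | CC(C)[C@@H]1CC[C@@](C=C)(C)C=C1O[Mg]Br | intermediate
8 | ethyl (2R)-2-[(1S,2R,5S)-2-ethenyl-2-methyl-6-oxo-5-(propan-2-yl)cyclohexyl]-2-hydroxyacetate (anti aldol; side chain trans to vinyl and to isopropyl) | CC(C)[C@@H]1CC[C@@](C=C)(C)[C@@H]([C@@H](O)C(=O)OCC)C1=O | intermediate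
9 | O4-diethylboron chelate of 8 | CC(C)[C@@H]1CC[C@@](C=C)(C)[C@@H]([C@@H](OB(CC)CC)C(=O)OCC)C1=O | intermediate
10 | ethyl (2R)-2-[(1R,2R,5S,6R)-2-ethenyl-6-hydroxy-2-methyl-5-(propan-2-yl)cyclohexyl]-2-hydroxyacetate (1,3-syn diol; O6 cis to isopropyl and vinyl, trans to the side chain) | CC(C)[C@@H]1CC[C@@](C=C)(C)[C@@H]([C@@H](O)C(=O)OCC)[C@@H]1O | intermediate
11 | benzaldehyde dimethyl acetal | COC(OC)c1ccccc1 | starting material
12 | O4/O6-benzylidene acetal of 10: 2-phenyl-1,3-dioxane trans-fused to ring B, with phenyl, ethyl ester and both ring B bonds equatorial on the dioxane; isopropyl and methyl axial on ring B | CC(C)[C@@H]1CC[C@@](C=C)(C)[C@@H]2[C@@H]1O[C@@H](c1ccccc1)O[C@H]2C(=O)OCC | intermediate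
13 | ozonide (1,2,4-trioxolane) of the vinyl group of 12 | CC(C)[C@@H]1CC[C@@](C3OCOO3)(C)[C@@H]2[C@@H]1O[C@@H](c1ccccc1)O[C@H]2C(=O)OCC | intermediate
14 | C10-formyl benzylidene acetal ester (12 with CHO in place of vinyl) | CC(C)[C@@H]1CC[C@@](C=O)(C)[C@@H]2[C@@H]1O[C@@H](c1ccccc1)O[C@H]2C(=O)OCC | intermediate
15 | phenyl vinyl sulfone | C=CS(=O)(=O)c1ccccc1 | starting material
16 | lithium ester enolate of 14 (C4=C15 exocyclic to the dioxane) | CC(C)[C@@H]1CC[C@@](C=O)(C)[C@@H]2[C@@H]1O[C@@H](c1ccccc1)OC2=C([O-])OCC.[Li+] | intermediate
17 | lithiated Michael adduct: C4 quaternary, carrying CH2–CH(Li)SO2Ph equatorial and the ester axial on the dioxane | CC(C)[C@@H]1CC[C@@](C=O)(C)[C@@H]2[C@@H]1O[C@@H](c1ccccc1)O[C@@]2(C(=O)OCC)C[CH-]S(=O)(=O)c1ccccc1.[Li+] | intermediate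
18 | ring A hydroxy sulfone: trans-decalin with equatorial 1-OH, equatorial 2-phenylsulfonyl, axial C15 ethyl ester on C4 and the O4/O6 benzylidene acetal | CC(C)[C@@H]1CC[C@@]2(C)[C@@H]3[C@@H]1O[C@@H](c1ccccc1)O[C@@]3(C(=O)OCC)C[C@@H](S(=O)(=O)c1ccccc1)[C@@H]2O | intermediate
19 | ethyl 4,6-O-benzylidene-1-hydroxy ester (18 with C2 = CH2) | CC(C)[C@@H]1CC[C@@]2(C)[C@@H]3[C@@H]1O[C@@H](c1ccccc1)O[C@@]3(C(=O)OCC)CC[C@@H]2O | intermediate
20 | 4,6-O-benzylidene-1,15-diol (19 with CH2OH in place of the ester) | CC(C)[C@@H]1CC[C@@]2(C)[C@@H]3[C@@H]1O[C@@H](c1ccccc1)O[C@@]3(CO)CC[C@@H]2O | intermediate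
21 | (1S,4S,5R,6R,7S,10S)-eudesmane-1,4,6,15-tetraol (trans-decalin; 1-OH, 4-OH and 6-OH equatorial; C15 and isopropyl axial) | CC(C)[C@@H]1CC[C@@]2(C)[C@H]([C@@H]1O)[C@](O)(CO)CC[C@@H]2O | intermediate
22 | (E)-β-bromostyrene | Br/C=C/c1ccccc1 | starting material
23 | tetramethyl orthocarbonate | COC(OC)(OC)OC | starting material
24 | (E)-styrylmagnesium bromide | Br[Mg]/C=C/c1ccccc1 | intermediate
25 | trimethyl orthocinnamate, (E)-(3,3,3-trimethoxyprop-1-en-1-yl)benzene | COC(OC)(OC)/C=C/c1ccccc1 | intermediate
26 | CNP0190302.1, the 4,6,15-O-orthocinnamate of 21 with free 1-OH | CC(C)[C@@H]1CC[C@@]2(C)[C@@H]3[C@@H]1O[C@]1(/C=C/c4ccccc4)OC[C@@]3(CC[C@@H]2O)O1 | target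

**Step count and risks**

Total step count: 11. Longest linear sequence: 10 (steps 1–9 and 11; step 10 is a side branch).

Most likely to fail, first: step 6. The hindered C4–H may enolise slowly, the amide or the enolate may attack the aldehyde, the vinyl sulfone may oligomerise before ring closure, or the first carbon–carbon bond may form with poor facial selectivity. The fallback separates the three events and sets out from 12. Deprotonation of 12 with LiN(iPr)2 in THF at −78 °C, with no aldehyde present, and addition of phenyl vinyl sulfone should give the protonated Michael adduct F1. Ozonolysis of its vinyl group (O3, then PPh3) should give the aldehyde sulfone F2. Substoichiometric KOtBu in THF/tBuOH at 0 °C should then close ring A by a reversible, thermodynamically controlled intramolecular sulfone aldol, and the route is rejoined at 18.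

Second: step 3. External hydride may enter the boron chelate from the wrong face, or the aldol of step 2 may carry the carbinol configuration that is mismatched with chelate control; either way the outcome is poor facial selectivity at C6. The fallback changes the control element to internal hydride delivery on the inverted carbinol and sets out from 8. Mitsunobu esterification of 8 (4-nitrobenzoic acid, PPh3, DIAD) should give the inverted 4-nitrobenzoate F3, and ethanolysis (K2CO3 cat., EtOH, 0 °C) the C4-epimeric aldol F4. Saksena–Evans reduction of F4 (Me4NBH(OAc)3, MeCN/AcOH, −30 °C) delivers hydride from the O4-bound borohydride on the side-chain face, where the anti rule and the ring geometry agree, and should give the 1,3-anti diol F5 with the same C6 configuration as 10. Under the conditions of steps 4 and 5, F5 should give the benzylidene acetal F6 (ester axial on the dioxane) and the aldehyde F7. Deprotonation of F7 gives the same enolate 16, so the route is rejoined at 18.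

Third: step 7. The basic reducing medium may open ring A by retro-aldol, or reductive elimination may give the C1–C2 alkene; any C1 epimer from step 6 would also be carried through. The fallback moves the desulfonylation to the ketone oxidation level and sets out from 18. Dess–Martin periodinane should give the β-keto sulfone F8, and Al(Hg) in THF/H2O should cleave the activated C–S bond to the C1 ketone F9. NaBH4 in MeOH at −20 °C should then add hydride axially, anti to the angular methyl, to give the equatorial alcohol without touching the ester, and the route is rejoined at 19.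

Further compounds
F1 | step 6 | Michael adduct of 12: C4 quaternary with CH2CH2SO2Ph equatorial and ester axial on the dioxane, vinyl still on C10 | CC(C)[C@@H]1CC[C@@](C=C)(C)[C@@H]2[C@@H]1O[C@@H](c1ccccc1)O[C@@]2(C(=O)OCC)CCS(=O)(=O)c1ccccc1
F2 | step 6 | aldehyde sulfone (F1 with CHO in place of vinyl; protonated form of 17) | CC(C)[C@@H]1CC[C@@](C=O)(C)[C@@H]2[C@@H]1O[C@@H](c1ccccc1)O[C@@]2(C(=O)OCC)CCS(=O)(=O)c1ccccc1
F3 | step 3 | 4-nitrobenzoate of the C4-inverted aldol | CC(C)[C@@H]1CC[C@@](C=C)(C)[C@@H]([C@H](OC(=O)c2ccc(cc2)[N+](=O)[O-])C(=O)OCC)C1=O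
F4 | step 3 | C4 epimer of 8 (syn aldol, 2S) | CC(C)[C@@H]1CC[C@@](C=C)(C)[C@@H]([C@H](O)C(=O)OCC)C1=O
F5 | step 3 | C4 epimer of 10 (1,3-anti diol, C6 as in 10) | CC(C)[C@@H]1CC[C@@](C=C)(C)[C@@H]([C@H](O)C(=O)OCC)[C@@H]1O
F6 | step 3 | C4 epimer of 12 (ester axial on the dioxane) | CC(C)[C@@H]1CC[C@@](C=C)(C)[C@@H]2[C@@H]1O[C@@H](c1ccccc1)O[C@@H]2C(=O)OCC
F7 | step 3 | C4 epimer of 14 | CC(C)[C@@H]1CC[C@@](C=O)(C)[C@@H]2[C@@H]1O[C@@H](c1ccccc1)O[C@@H]2C(=O)OCC
F8 | step 7 | β-keto sulfone (18 oxidised at C1; C2 epimerisable) | CC(C)[C@@H]1CC[C@@]2(C)[C@@H]3[C@@H]1O[C@@H](c1ccccc1)O[C@@]3(C(=O)OCC)CC(S(=O)(=O)c1ccccc1)C2=O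
F9 | step 7 | C1 ketone (19 oxidised at C1) | CC(C)[C@@H]1CC[C@@]2(C)[C@@H]3[C@@H]1O[C@@H](c1ccccc1)O[C@@]3(C(=O)OCC)CCC2=O
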